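The numbers in the tables are calculated on assumed constants, and the scatter is random.

If the partner, the limiting reagent, is followed through its ledger entry by entry, the flask with 0.900 equiv can be reckoned from the ash and oak runs.

| setting | ash | oak | flask |
|---|---|---|---|
| solid substrate | 2.1 M | 2.1 M | 2.1 M |
| partner | 0.45 equiv | 0.68 equiv | 0.900 equiv |
| remark | run made earlier | run made earlier |  |
| time |  |  | 20 h |

| run | time / h | reactive form / % | product / % |
|---|---|---|---|
| ash | 0.500 | 17.4 | 5.0 |
| ash | 1.00 | 24.8 | 16.4 |
| ash | 2.00 | 38.9 | 35.5 |
| ash | 3.00 | 37.0 | 42.5 |
| ash | 6.00 | 35.8 | 46.8 |
| ash | 12.0 | 34.8 | 44.4 |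
| ash | 25.0 | 36.2 | 45.4 |
| oak | 0.500 | 14.1 | 7.8 |
| oak | 1.00 | 21.8 | 25.0 |
| oak | 2.00 | 33.0 | 49.6 |
| oak | 3.00 | 25.2 | 61.1 |
| oak | 6.00 | 23.6 | 65.2 |
| oak | 12.0 | 19.4 | 70.5 |
| oak | 25.0 | 22.2 | 68.2 |

(each reading ± 1 percentage point)

- as a solid, counted per litre of solution: solid substrate
- at the start none of the solid substrate is in solution

1. the best time, 20 h at the latest, for reactive form
2. the amount of reactive form, in percent of the solid substrate charged, at that time

The first entry is product. The ash run levels near 45.4% on 45.0% of partner charged and the oak run near 68.2% on 68.0%, so a unit of partner coupled is read as a unit of product.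

The second entry is the part of the solid substrate charge that stays uncoupled. Taken together, the late readings of both runs show a share of it as reactive form of 66.3%, a value that carries their scatter.

The third entry is the partner coupled up to the peak, which both runs read at 2.00 h. Partner is taken to lose a fixed fraction per unit of reactive form per hour, so its rate integrates to a logarithm: the log of its fall equals a constant times the area under reactive form. If the curves keep their shape, that area follows the peak. The clearance number is therefore the natural log of partner's fall up to the peak, divided by the peak as a fraction of the charge. Ash and oak together give 3.98.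

My own reckoning treats the solid as dissolved at the peak:

coupled = partner charged × (whole charge − exp(−clearance × peak))

peak = share × (whole charge − coupled)

Starting from a trial peak of 33.1%, the lines return 22.6%. The midpoint 27.9% returns 26.3%, and the next midpoint 27.1% returns 26.9%. My reckoning thus puts the flask's peak at 27.0% near 2.00 h.

If the flask's partner ends wholly coupled, the books close at 6.63% of reactive form, less than the reckoned peak, so the reckoned best time stays at the peak.

The forecast gives 2 h and 27%, holding that “the maximum sits at the kink”.

The flask gives 26.9% at 1.90 h.

    starting material ⇌ reactive form (K = 1.90, k = 1.80 /min)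
    partner + reactive form → product (k = 0.0260 /M/min)
    solid substrate ⇌ starting material, rate k3*(cs3 - [starting material]) while solid is left; crystals form when [starting material] > cs3 (solubility = 0.830 M, k = 0.0290 /min)

At 0.859 h reactive form in this flask falls back 26 times faster than it goes on to product. At the best time in this flask, reactive form makes up 65.1% of reactive form and starting material together. This flask's clearance number, with 34.9% of its partner charge left at 1.91 h, comes to 3.91. For the neighbour flask with 0.540 equiv, the two lines fed its peak of 37.5% return 38.5%.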